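The route is written in halimane numbering. It rests on cutting C9–C11, the bond from the quaternary ring-B carbon to the side chain. C9 is allylic to the C1=C10 alkene shared by rings A and B, so this alkene is read as a spent C1 enolate. A homoallyl cuprate carrying the whole C11–C16 chain adds 1,4 to a bicyclic enone, a ring-locked s-cis 2-alkylidenecyclohexanone (C1 ketone, tetrasubstituted C9=C10), and the enolate is trapped as its triflate. One operation forms C9–C11, sets the C9 quaternary centre anti to the C8 methyl and fixes the alkene position. The enone arises from (R)-β-citronellene by Wacker oxidation, cross-metathesis, asymmetric Diels–Alder reaction and aldol condensation.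

Key step: step 12

Numbering and faces: ring A is C1–C5 and C10, and ring B is C5–C10. C11–C15 form the chain, and C16 is the methyl on C13. C17 is the methyl on C8, C18 the carboxyl carbon on C4, C19 the methyl on C4, and C20 the methyl on C9. The β face is the one that carries H5.

Assumption: the (R)-configured oxazaborolidinium of step 4 is taken to expose the Cα-Si/Cβ-Re face of the enal dienophile. If the sense is the opposite, the equally available (S)-antipode is used and nothing else changes.

Step 1
Reactants: 1 (R)-β-citronellene [(3R)-3,7-dimethylocta-1,6-diene]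
Product: 2 (3R)-3,7-dimethyloct-6-en-2-one
Conditions: PdCl2 (10 mol %), CuCl (30 mol %), O2 (1 atm), DMF–H2O 7:1, rt
Reagents that add atoms: water (SMILES O)
Why: Tsuji–Wacker oxidation, in which Markovnikov hydroxypalladation takes place only at the monosubstituted alkene while the trisubstituted alkene stays inert, so the chiral-pool centre becomes C8 (R) next to the future C9 ketone.

Step 2
Reactants: 2 (3R)-3,7-dimethyloct-6-en-2-one; 3 methacrolein
Product: 4 (2E,6R)-2,6-dimethyl-7-oxooct-2-enal
Conditions: second-generation Hoveyda–Grubbs catalyst (3 mol %), 3 (8 equiv), CH2Cl2, 40 °C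
Reagents that add atoms: none
Why: Olefin cross-metathesis, in which the isopropylidene terminus is exchanged for the methacrolein alkylidene with loss of volatile isobutene, and the conjugated trisubstituted enal should form as the favoured E isomer, whose geometry later encodes the C4/C5 relationship.

Step 3
Reactants: 5 methyl vinyl ketone (but-3-en-2-one)
Product: 6 2-(triisopropylsilyloxy)buta-1,3-diene
Conditions: TIPSOTf, Et3N, Et2O, 0 °C to rt
Reagents that add atoms: triisopropylsilyl triflate (SMILES CC(C)[Si](C(C)C)(C(C)C)OS(=O)(=O)C(F)(F)F)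
Why: Soft enolisation and O-silylation of the methyl ketone give the 2-silyloxydiene, and the bulky silyl group keeps it intact under the strongly acidic catalyst of step 4.

Step 4
Reactants: 4 (2E,6R)-2,6-dimethyl-7-oxooct-2-enal; 6 2-(triisopropylsilyloxy)buta-1,3-diene
Product: 8 (1S,2S)-1-methyl-2-[(3R)-3-methyl-4-oxopentyl]-4-oxocyclohexane-1-carbaldehyde, via cycloadduct 7 (not isolated)
Conditions: (R)-1-(2-methylphenyl)-3,3-diphenyltetrahydro-1H,3H-pyrrolo[1,2-c][1,3,2]oxazaborole (20 mol %), Tf2NH (18 mol %), CH2Cl2, −78 to −40 °C; then 48 % aq HF, MeCN, 0 °C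
Reagents that add atoms: none
Why: Catalytic enantioselective Diels–Alder reaction, in which the nucleophilic CH2 terminus of the silyloxydiene bonds to the enal β-carbon C5 (para orientation), suprafacial addition to the E-enal places CHO cis to H5, and the chiral Lewis acid shields one enal face so that 4S,5S arises under catalyst control regardless of the remote C8 centre, after which HF frees the C1 ketone.

Step 5
Reactants: 8 (1S,2S)-1-methyl-2-[(3R)-3-methyl-4-oxopentyl]-4-oxocyclohexane-1-carbaldehyde
Product: 9 (1S,2S)-1-methyl-2-[(3R)-3-methyl-4-oxopentyl]-4-oxocyclohexane-1-carboxylic acid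
Conditions: NaClO2, NaH2PO4, 2-methylbut-2-ene, t-BuOH–H2O, rt
Reagents that add atoms: sodium chlorite (SMILES [Na+].[O-]Cl=O)
Why: Pinnick oxidation turns the non-enolisable neopentyl aldehyde into the acid in a mild phosphate buffer that leaves both ketones and the C8 centre alone, and it removes the aldehyde before it can act as an aldol acceptor.

Step 6
Reactants: 9 (1S,2S)-1-methyl-2-[(3R)-3-methyl-4-oxopentyl]-4-oxocyclohexane-1-carboxylic acid
Product: 10 2-(trimethylsilyl)ethyl (1S,2S)-1-methyl-2-[(3R)-3-methyl-4-oxopentyl]-4-oxocyclohexane-1-carboxylate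
Conditions: 2-(trimethylsilyl)ethanol, PPh3, DIAD, THF, 0 °C to rt
Reagents that add atoms: 2-(trimethylsilyl)ethanol (SMILES C[Si](C)(C)CCO)
Why: Mitsunobu esterification, in which the hindered tertiary carboxylate acts only as nucleophile toward the activated primary alcohol so that crowding at C4 does not matter, and the resulting fluoride-labile ester tolerates enamines, cuprates and palladium.

Step 7
Reactants: 10 2-(trimethylsilyl)ethyl (1S,2S)-1-methyl-2-[(3R)-3-methyl-4-oxopentyl]-4-oxocyclohexane-1-carboxylate
Product: 11 2-(trimethylsilyl)ethyl (1S,6R,8aS)-1,5,6-trimethyl-4-oxo-1,2,3,4,6,7,8,8a-octahydronaphthalene-1-carboxylate (4S,5S,8R in halimane numbering)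
Conditions: pyrrolidine (1.2 equiv), AcOH (1.2 equiv), toluene, 4 Å MS, 80 °C; then aq NaOAc–AcOH, rt
Reagents that add atoms: none
Why: Enamine-mediated intramolecular aldol condensation of a 1,7-diketone, in which only attack of C10 on C9 gives a six-membered ring that can lose water (closure from C2 would be eight-membered and the bridged C8-to-C1 ketol cannot dehydrate and reverts), while the amine buffer engages the unhindered ring ketone in preference to the branched methyl ketone and so should spare the C8–H.

Step 8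
Reactants: 12 4-(tert-butyldimethylsilyloxy)but-1-yne
Product: 15 (E)-5-(tert-butyldimethylsilyloxy)-3-methylpent-2-en-1-ol, via alkenylalane 13 (not isolated), via lithium alanate 14 (not isolated)
Conditions: Me3Al (2.5 equiv), Cp2ZrCl2 (25 mol %), CH2Cl2, 0 °C to rt; n-BuLi, hexane–THF, −78 °C; (CH2O)n, THF, rt; 1 M HCl
Reagents that add atoms: trimethylaluminium (SMILES C[Al](C)C); paraformaldehyde, counted as formaldehyde (SMILES C=O)
Why: Zirconium-catalysed Negishi carboalumination adds methyl and aluminium syn across the alkyne with aluminium at the terminus, and hydroxymethylation of the derived alanate with retention fixes the E geometry of C13=C14.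

Step 9
Reactants: 15 (E)-5-(tert-butyldimethylsilyloxy)-3-methylpent-2-en-1-ol
Product: 16 (E)-5-(tert-butyldimethylsilyloxy)-1-(tert-butyldiphenylsilyloxy)-3-methylpent-2-ene
Conditions: TBDPSCl, imidazole, CH2Cl2, rt
Reagents that add atoms: tert-butylchlorodiphenylsilane (SMILES CC(C)(C)[Si](Cl)(c1ccccc1)c1ccccc1)
Why: Standard imidazole-promoted O-silylation, with the more acid-stable silyl group placed on the allylic oxygen so that the two ends can be told apart in step 10.

Step 10
Reactants: 16 (E)-5-(tert-butyldimethylsilyloxy)-1-(tert-butyldiphenylsilyloxy)-3-methylpent-2-ene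
Product: 17 (E)-5-(tert-butyldiphenylsilyloxy)-3-methylpent-3-en-1-ol
Conditions: camphorsulfonic acid (10 mol %), MeOH–CH2Cl2 1:1, 0 °C
Reagents that add atoms: none
Why: Acid-catalysed methanolysis of silyl ethers removes the primary tert-butyldimethylsilyl group much faster than the bulkier tert-butyldiphenylsilyl group.

Step 11
Reactants: 17 (E)-5-(tert-butyldiphenylsilyloxy)-3-methylpent-3-en-1-ol
Product: 18 (E)-tert-butyl[(5-iodo-3-methylpent-2-en-1-yl)oxy]diphenylsilane
Conditions: I2, PPh3, imidazole, CH2Cl2, 0 °C to rt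
Reagents that add atoms: iodine (SMILES II)
Why: Appel-type iodination (SN2 displacement of an alkoxyphosphonium ion) runs under nearly neutral conditions and leaves the allylic silyl ether and the alkene geometry untouched.

Step 12
Reactants: 11 2-(trimethylsilyl)ethyl (1S,6R,8aS)-1,5,6-trimethyl-4-oxo-1,2,3,4,6,7,8,8a-octahydronaphthalene-1-carboxylate; 18 (E)-tert-butyl[(5-iodo-3-methylpent-2-en-1-yl)oxy]diphenylsilane
Product: 22 2-(trimethylsilyl)ethyl (4S,5S,8R,9S)-15-(tert-butyldiphenylsilyloxy)-1-(trifluoromethylsulfonyloxy)halima-1(10),13E-dien-18-oate, via organolithium 19 (not isolated), via cuprate 20 (not isolated), via lithium enolate 21 (not isolated)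
Conditions: 18 (3 equiv), t-BuLi (6 equiv), Et2O–pentane, −78 °C; CuI (1.5 equiv), Et2O–Me2S, −78 to −35 °C; 11, Et2O, −78 to −20 °C; N-(5-chloropyridin-2-yl)bis(trifluoromethanesulfonimide), THF–DMPU, −78 to 0 °C; aq NH4Cl
Reagents that add atoms: N-(5-chloropyridin-2-yl)bis(trifluoromethanesulfonimide) (SMILES FC(F)(F)S(=O)(=O)N(c1ccc(Cl)cn1)S(=O)(=O)C(F)(F)F)
Why: Iodine–lithium exchange and CuI give lithium dialkylcuprate 20, which binds the C9=C10 π bond of 11, adds oxidatively to a β-cuprio enolate of trivalent copper and reductively eliminates to forge C9–C11, leaving lithium enolate 21 that is O-sulfonylated in the same flask. The closest known reaction type is cuprate 1,4-addition to tetrasubstituted, fixed s-cis 2-alkylidenecyclohexanones of the pulegone class, combined with regiospecific trapping of the enolate as its enol triflate. No ring is closed. The only new stereocentre, C9, is controlled by C8: A(1,2) strain with the C9 methyl holds the C8 methyl pseudoaxial on the α face of the ring-B half-chair (H5 pseudoaxial on the β face), so the cuprate should enter axially from the β face, anti to that methyl, placing the chain trans to C17 and the two methyls cis (9S). The step needs 1,4- over 1,2-addition, secured by the soft cuprate and the coplanar s-cis enone; it needs the ester to stay untouched, secured by the neopentyl position of C18; and it needs an enolate that does not drift to C2, secured by the aprotic medium and fast O-triflation. The C1=C10 enol triflate thus stores the alkene position of the target.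

Step 13
Reactants: 22 2-(trimethylsilyl)ethyl (4S,5S,8R,9S)-15-(tert-butyldiphenylsilyloxy)-1-(trifluoromethylsulfonyloxy)halima-1(10),13E-dien-18-oate
Product: 23 2-(trimethylsilyl)ethyl (4S,5S,8R,9S)-15-(tert-butyldiphenylsilyloxy)halima-1(10),13E-dien-18-oate
Conditions: Pd(OAc)2 (10 mol %), PPh3 (20 mol %), HCO2H (3 equiv), Et3N (5 equiv), DMF, 60 °C
Reagents that add atoms: none
Why: Palladium-catalysed formate reduction of an enol triflate (oxidative addition of zerovalent palladium, formate exchange, decarboxylation, C–H reductive elimination) replaces OTf by H without moving the alkene, so C1=C10 follows from the enolate regiochemistry.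

Step 14
Reactants: 23 2-(trimethylsilyl)ethyl (4S,5S,8R,9S)-15-(tert-butyldiphenylsilyloxy)halima-1(10),13E-dien-18-oate
Product: 24 (4S,5S,8R,9S)-15-hydroxyhalima-1(10),13E-dien-18-oic acid
Conditions: TBAF (5 equiv), THF, 0 to 40 °C; cold 0.5 M HCl
Reagents that add atoms: none
Why: Fluoride-induced desilylation attacks silicon only, cleaving the silyl ether and fragmenting the 2-(trimethylsilyl)ethyl ester by β-elimination to carboxylate, ethylene and Me3SiF, so the crowded C18 carbonyl never has to be attacked.

Step 15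
Reactants: 24 (4S,5S,8R,9S)-15-hydroxyhalima-1(10),13E-dien-18-oic acid
Product: 25 (4S,5S,8R,9S)-15-(propanoyloxy)halima-1(10),13E-dien-18-oic acid (target)
Conditions: propionic anhydride (1.5 equiv), pyridine, DMAP (5 mol %), CH2Cl2, 0 °C to rt; then aq NaHCO3 stir and acidification to pH 3
Reagents that add atoms: propionic anhydride (SMILES CCC(=O)OC(=O)CC)
Why: DMAP-catalysed acylation takes the primary allylic alcohol, and any mixed anhydride formed at the hindered C18 carboxyl is hydrolysed at its unhindered propionyl carbonyl during the aqueous stir, which returns the free acid.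

Compound list
1 | (R)-β-citronellene, (3R)-3,7-dimethylocta-1,6-diene | C=C[C@H](C)CCC=C(C)C | starting material
2 | (3R)-3,7-dimethyloct-6-en-2-one | CC(=O)[C@H](C)CCC=C(C)C | intermediate
3 | methacrolein | C=C(C)C=O | starting material
4 | (2E,6R)-2,6-dimethyl-7-oxooct-2-enal | CC(=O)[C@H](C)CC/C=C(\C)C=O | intermediate
5 | methyl vinyl ketone | C=CC(C)=O | starting material
6 | 2-(triisopropylsilyloxy)buta-1,3-diene | C=CC(=C)O[Si](C(C)C)(C(C)C)C(C)C | intermediate
7 | (1S,6S)-1-methyl-6-[(3R)-3-methyl-4-oxopentyl]-4-(triisopropylsilyloxy)cyclohex-3-ene-1-carbaldehyde | CC(C)[Si](OC1=CC[C@](C)(C=O)[C@@H](CC[C@@H](C)C(C)=O)C1)(C(C)C)C(C)C | intermediate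
8 | (1S,2S)-1-methyl-2-[(3R)-3-methyl-4-oxopentyl]-4-oxocyclohexane-1-carbaldehyde | O=C1CC[C@](C)(C=O)[C@@H](CC[C@@H](C)C(C)=O)C1 | intermediate
9 | (1S,2S)-1-methyl-2-[(3R)-3-methyl-4-oxopentyl]-4-oxocyclohexane-1-carboxylic acid | O=C1CC[C@](C)(C(=O)O)[C@@H](CC[C@@H](C)C(C)=O)C1 | intermediate
10 | 2-(trimethylsilyl)ethyl (1S,2S)-1-methyl-2-[(3R)-3-methyl-4-oxopentyl]-4-oxocyclohexane-1-carboxylate | O=C1CC[C@](C)(C(=O)OCC[Si](C)(C)C)[C@@H](CC[C@@H](C)C(C)=O)C1 | intermediate
11 | 2-(trimethylsilyl)ethyl (1S,6R,8aS)-1,5,6-trimethyl-4-oxo-1,2,3,4,6,7,8,8a-octahydronaphthalene-1-carboxylate | O=C1CC[C@](C)(C(=O)OCC[Si](C)(C)C)[C@H]2CC[C@@H](C)C(C)=C12 | intermediate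
12 | 4-(tert-butyldimethylsilyloxy)but-1-yne | C#CCCO[Si](C)(C)C(C)(C)C | starting material
13 | (E)-[4-(tert-butyldimethylsilyloxy)-2-methylbut-1-en-1-yl]dimethylalane | C[Al](C)/C=C(\C)CCO[Si](C)(C)C(C)(C)C | intermediate
14 | lithium butyl[(E)-4-(tert-butyldimethylsilyloxy)-2-methylbut-1-en-1-yl]dimethylalanate | [Li+].CCCC[Al-](C)(C)/C=C(\C)CCO[Si](C)(C)C(C)(C)C | intermediate
15 | (E)-5-(tert-butyldimethylsilyloxy)-3-methylpent-2-en-1-ol | OC/C=C(\C)CCO[Si](C)(C)C(C)(C)C | intermediate
16 | (E)-5-(tert-butyldimethylsilyloxy)-1-(tert-butyldiphenylsilyloxy)-3-methylpent-2-ene | CC(C)(C)[Si](OC/C=C(\C)CCO[Si](C)(C)C(C)(C)C)(c1ccccc1)c1ccccc1 | intermediate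
17 | (E)-5-(tert-butyldiphenylsilyloxy)-3-methylpent-3-en-1-ol | OCC/C(C)=C/CO[Si](c1ccccc1)(c1ccccc1)C(C)(C)C | intermediate
18 | (E)-tert-butyl[(5-iodo-3-methylpent-2-en-1-yl)oxy]diphenylsilane | ICC/C(C)=C/CO[Si](c1ccccc1)(c1ccccc1)C(C)(C)C | intermediate
19 | (E)-[5-(tert-butyldiphenylsilyloxy)-3-methylpent-3-en-1-yl]lithium | [Li]CC/C(C)=C/CO[Si](c1ccccc1)(c1ccccc1)C(C)(C)C | intermediate
20 | lithium bis[(E)-5-(tert-butyldiphenylsilyloxy)-3-methylpent-3-en-1-yl]cuprate | [Li+].CC(C)(C)[Si](OC/C=C(\C)CC[Cu-]CC/C(C)=C/CO[Si](c1ccccc1)(c1ccccc1)C(C)(C)C)(c1ccccc1)c1ccccc1 | intermediate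
21 | lithium 1(10)-enolate of 2-(trimethylsilyl)ethyl (4S,5S,8R,9S)-15-(tert-butyldiphenylsilyloxy)-1-oxohalim-13E-en-18-oate | [Li+].CC(C)(C)[Si](OC/C=C(\C)CC[C@]1(C)C2=C([O-])CC[C@](C)(C(=O)OCC[Si](C)(C)C)[C@H]2CC[C@H]1C)(c1ccccc1)c1ccccc1 | intermediate
22 | 2-(trimethylsilyl)ethyl (4S,5S,8R,9S)-15-(tert-butyldiphenylsilyloxy)-1-(trifluoromethylsulfonyloxy)halima-1(10),13E-dien-18-oate | CC(C)(C)[Si](OC/C=C(\C)CC[C@]1(C)C2=C(OS(=O)(=O)C(F)(F)F)CC[C@](C)(C(=O)OCC[Si](C)(C)C)[C@H]2CC[C@H]1C)(c1ccccc1)c1ccccc1 | intermediate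
23 | 2-(trimethylsilyl)ethyl (4S,5S,8R,9S)-15-(tert-butyldiphenylsilyloxy)halima-1(10),13E-dien-18-oate | CC(C)(C)[Si](OC/C=C(\C)CC[C@]1(C)C2=CCC[C@](C)(C(=O)OCC[Si](C)(C)C)[C@H]2CC[C@H]1C)(c1ccccc1)c1ccccc1 | intermediate
24 | (4S,5S,8R,9S)-15-hydroxyhalima-1(10),13E-dien-18-oic acid | OC/C=C(\C)CC[C@]1(C)C2=CCC[C@](C)(C(=O)O)[C@H]2CC[C@H]1C | intermediate
25 | (1S,5S,6R,8aS)-1,5,6-trimethyl-5-[(E)-3-methyl-5-(propanoyloxy)pent-3-en-1-yl]-1,2,3,5,6,7,8,8a-octahydronaphthalene-1-carboxylic acid | CCC(=O)OC/C=C(\C)CC[C@]1(C)C2=CCC[C@](C)(C(=O)O)[C@H]2CC[C@H]1C | target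

Total step count: 15. Longest linear sequence: 10 steps (1, 2, 4, 5, 6, 7, 12, 13, 14, 15).

Steps most likely to fail

1. Step 12.
- **What may go wrong:** The primary alkyl cuprate may decay thermally before it transfers its group to the crowded β-carbon. 1,2-Addition or γ-deprotonation may compete. O-sulfonylation of the congested enolate may be slow enough for protons to scramble.

2. Step 4.
- **What may go wrong:** The trisubstituted enal may react sluggishly, the distal ketone may sequester the catalyst, the diene may be protodesilylated, and facial discrimination may be poor.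
- **Fallback:** A far more nucleophilic diene is used, with a later saturation. Setting out from 4, commercial (E)-3-(tert-butyldimethylsilyloxy)-N,N-dimethylbuta-1,3-dien-1-amine is added in CH2Cl2 with a chiral (salen)CrSbF6 complex, its antipode chosen as for step 4. This should give the amino cycloadduct F1 with the same regiochemistry and the same stereospecific C4/C5 relationship. HF in MeCN cleaves the silyl enol ether and eliminates the amine to give the cyclohexenone aldehyde F2. Hydrogenation of the disubstituted enone alkene (H2, Pd/C, EtOAc) comes back to 8.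

3. Step 7.
- **What may go wrong:** Closure may be slow and reversible, with unproductive enamine formation toward C2. During that time the C8–H next to the C9 ketone can exchange, so the chiral-pool centre drifts, or the alkene may settle out of conjugation.
- **Fallback:** Ring B is closed by palladium-catalysed ketone α-alkenylation, so that C9 is never a ketone while ring B is open. Setting out from 2, kinetic deprotonation at the methyl group (LDA, THF, −78 °C) and PhNTf2 give the 1-alken-2-yl triflate F3, in which C8 is merely allylic. This triflate is taken through the operations of steps 2, 4, 5 and 6 unchanged. The sequence passes through the enal F4, the silyloxy cycloadduct F5, the keto aldehyde F6, the keto acid F7 and the 2-(trimethylsilyl)ethyl ester F8. Pd(PPh3)4 and PhOK in THF at reflux then join C10 to C9; this closure is six-membered, whereas closure at C2 would be eight-membered. It gives the exo-methylene ketone F9, which the base moves into conjugation to deliver 11.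

Further compounds
F1 | step 4 | 4-(tert-butyldimethylsilyloxy)-2-(dimethylamino)-1-methyl-6-[(3R)-3-methyl-4-oxopentyl]cyclohex-3-ene-1-carbaldehyde (NMe2 cis to CHO, other centres as in 8) | CN(C)[C@H]1C=C(O[Si](C)(C)C(C)(C)C)C[C@H](CC[C@@H](C)C(C)=O)[C@@]1(C)C=O
F2 | step 4 | 2,3-didehydro analogue of 8 (1-methyl-6-[(3R)-3-methyl-4-oxopentyl]-4-oxocyclohex-2-ene-1-carbaldehyde, centres as in 8) | O=C1C=C[C@](C)(C=O)[C@@H](CC[C@@H](C)C(C)=O)C1
F3 | step 7 | (3R)-3,7-dimethylocta-1,6-dien-2-yl trifluoromethanesulfonate | C=C(OS(=O)(=O)C(F)(F)F)[C@H](C)CCC=C(C)C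
F4 | step 7 | (3R,6E)-3,7-dimethyl-8-oxoocta-1,6-dien-2-yl trifluoromethanesulfonate | C=C(OS(=O)(=O)C(F)(F)F)[C@H](C)CC/C=C(\C)C=O
F5 | step 7 | analogue of 7 with C9 as 1-alken-2-yl triflate | CC(C)[Si](OC1=CC[C@](C)(C=O)[C@@H](CC[C@@H](C)C(=C)OS(=O)(=O)C(F)(F)F)C1)(C(C)C)C(C)C
F6 | step 7 | analogue of 8 with C9 as 1-alken-2-yl triflate | O=C1CC[C@](C)(C=O)[C@@H](CC[C@@H](C)C(=C)OS(=O)(=O)C(F)(F)F)C1
F7 | step 7 | analogue of 9 with C9 as 1-alken-2-yl triflate | O=C1CC[C@](C)(C(=O)O)[C@@H](CC[C@@H](C)C(=C)OS(=O)(=O)C(F)(F)F)C1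
F8 | step 7 | analogue of 10 with C9 as 1-alken-2-yl triflate | O=C1CC[C@](C)(C(=O)OCC[Si](C)(C)C)[C@@H](CC[C@@H](C)C(=C)OS(=O)(=O)C(F)(F)F)C1
F9 | step 7 | β,γ-unsaturated isomer of 11 with exocyclic C9=C20 methylene (C10 unassigned, lost on conjugation) | O=C1CC[C@](C)(C(=O)OCC[Si](C)(C)C)[C@H]2CC[C@@H](C)C(=C)C12
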